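**Strategy**

Ring numbering: C1 is the CH carrying the hydroxypentenyl chain, C2 the quaternary carbon, C3 the CHBr, C6 the ring carbinol. Everything rests on a [3+3] annulation that exploits the 1,3-related, methyl-bearing carbons C6 and C2 flanking C1: this triad is the lactone carbonyl, α-carbon and acetyl carbonyl of 2-acetylbutyrolactone, and C3–C4–C5 is 1-chloro-3-iodopropane. One SmI2 operation forms C2–C3 (Barbier addition) and C5–C6 (acyl substitution that opens the lactone and frees the side-chain handle); dehydration gives a 2-substituted 3-methylcyclohexenone. Bromine then enters at the γ-carbon C3, anti conjugate allylation builds C2, and C6 becomes the carbinol.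

Key step: step 1

Remark: compounds 1, 2, 14, 15 and 21 are taken as commercial; the C1–C6 ring numbering defined above is used in all Why lines.

**Route**

Step 1
Reactants: 1 3-acetyloxolan-2-one (2-acetylbutyrolactone); 2 1-chloro-3-iodopropane
Product: 5 2-(2-hydroxyethyl)-3-methylcyclohex-2-en-1-one, via chloro lactone adduct 3 (not isolated), via hydroxy ketone 4 (not isolated)
Conditions: SmI2 (4.5 equiv), NiI2 (2 mol %), THF, 0 °C; then hν (visible), rt; 1 M HCl, rt
Reagents that add atoms: none
Why: SmI2 (NiI2-catalysed) reduces the C–I bond first and the alkylsamarium adds to the samarium-chelated acetyl ketone (Barbier reaction, C2–C3); under visible light the C–Cl bond is then reduced and the new alkylsamarium attacks the lactone carbonyl in a 6-exo-trig nucleophilic acyl substitution (C5–C6) that releases the ring oxygen as the 2-hydroxyethyl alkoxide. The closest known reaction type is the SmI2-promoted annulation of chloro-iodoalkanes with keto esters (sequential Barbier addition and nucleophilic acyl substitution). The carbocycle is closed by the second event only, and the bicyclic samarium hemiketal should shield the new ketone from further reduction until work-up. The two stereocentres of 4 (C1 and C2) need no control, because acid dehydration removes both and gives the conjugated tetrasubstituted enone. The selectivity needed is chemoselectivity, iodide before chloride and ketone before lactone, which should be secured by the reduction potentials (C–I reacts in the dark, C–Cl only on irradiation) and by the higher electrophilicity of the chelated ketone.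

Step 2
Reactants: 5 2-(2-hydroxyethyl)-3-methylcyclohex-2-en-1-one
Product: 6 2-[2-(acetyloxy)ethyl]-3-methylcyclohexa-1,3-dien-1-yl acetate
Conditions: isopropenyl acetate, TsOH·H2O (cat.), reflux
Reagents that add atoms: isopropenyl acetate, CC(=C)OC(C)=O
Why: Acid-catalysed enol acetylation under thermodynamic control should give the linearly conjugated endocyclic dienyl acetate (and acetylate the primary alcohol), which makes C3 the nucleophilic γ-terminus (dienol ester formation).

Step 3
Reactants: 6 2-[2-(acetyloxy)ethyl]-3-methylcyclohexa-1,3-dien-1-yl acetate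
Product: 7 2-(3-hydroxy-2-methyl-6-oxocyclohex-1-en-1-yl)ethyl acetate (racemic)
Conditions: mCPBA, NaHCO3, CH2Cl2–H2O, 0 °C
Reagents that add atoms: 3-chloroperoxybenzoic acid, OOC(=O)c1cccc(Cl)c1
Why: The peracid should attack the γ,δ-double bond (C2=C3) of the dienyl acetate and the epoxide should collapse with loss of the enol acetyl group to the γ-hydroxy enone, as in the 6-hydroxylation of steroidal dienol acetates (vinylogous Rubottom-type oxidation); C3 is formed racemic here.

Step 4
Reactants: 7 2-(3-hydroxy-2-methyl-6-oxocyclohex-1-en-1-yl)ethyl acetate (racemic)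
Product: 8 (1R)-3-[2-(acetyloxy)ethyl]-2-methyl-4-oxocyclohex-2-en-1-yl acetate
Conditions: Burkholderia cepacia lipase (Amano PS), vinyl acetate, MTBE, 30 °C, stopped near half conversion; chromatography
Reagents that add atoms: vinyl acetate, CC(=O)OC=C
Why: Lipase-catalysed transesterification (kinetic resolution) should acylate the (R)-carbinol, whose larger substituent is the methyl-bearing alkene carbon, and leave (S)-7 behind; this sets C3, the stereocentre from which all ring centres are later relayed.

Step 5
Reactants: 8 (1R)-3-[2-(acetyloxy)ethyl]-2-methyl-4-oxocyclohex-2-en-1-yl acetate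
Product: 9 (4R)-4-hydroxy-2-(2-hydroxyethyl)-3-methylcyclohex-2-en-1-one
Conditions: K2CO3 (cat.), MeOH, 0 °C
Reagents that add atoms: none
Why: Mild base-catalysed transesterification should remove both acetates without touching the γ-hydroxy enone or the C3 centre.

Step 6
Reactants: 9 (4R)-4-hydroxy-2-(2-hydroxyethyl)-3-methylcyclohex-2-en-1-one
Product: 10 (4S)-4-bromo-2-(2-bromoethyl)-3-methylcyclohex-2-en-1-one
Conditions: CBr4, PPh3, CH2Cl2, −20 to 0 °C; used at once
Reagents that add atoms: tetrabromomethane, BrC(Br)(Br)Br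
Why: Appel reaction: both alcohols are replaced by bromide, the secondary allylic one by SN2 with inversion (R to S) while C2 is still sp2, so the bromide is never introduced at a neopentyl centre; low temperature and the absence of added bromide salt should limit racemisation.

Step 7
Reactants: 10 (4S)-4-bromo-2-(2-bromoethyl)-3-methylcyclohex-2-en-1-one
Product: 12 (2S,3S,4S)-4-bromo-2-(2-bromoethyl)-3-methyl-3-(prop-2-en-1-yl)cyclohexan-1-one, via trichlorotitanium enolate 11 (not isolated)
Conditions: TiCl4, allylSiMe3, CH2Cl2, −78 °C; aq NaHCO3; then TsOH (cat.), CH2Cl2, rt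
Reagents that add atoms: allyltrimethylsilane, C=CC[Si](C)(C)C
Why: Hosomi–Sakurai conjugate allylation: the TiCl4-activated enone should be attacked at C2 anti to the C3–Br bond, which 1,2-allylic strain with the C2 methyl holds pseudoaxial, so the quaternary centre forms with allyl trans to bromine; C1, α to the ketone, should equilibrate under acid to the equatorial side chain (cis to the C2 methyl).

Step 8
Reactants: 12 (2S,3S,4S)-4-bromo-2-(2-bromoethyl)-3-methyl-3-(prop-2-en-1-yl)cyclohexan-1-one
Product: 13 (1S,2S,3R)-1-bromo-3-(2-bromoethyl)-2-methyl-4-methylidene-2-(prop-2-en-1-yl)cyclohexane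
Conditions: Zn, CH2Br2, TiCl4, THF–CH2Cl2, 0 °C to rt
Reagents that add atoms: dibromomethane, BrCBr
Why: Takai–Lombardo methylenation with the non-basic CH2(ZnBr)2/TiCl4 reagent should convert the hindered, enolisable ketone to the exocyclic alkene without forming an enolate that could displace either bromide.

Step 9
Reactants: 14 (R)-lactic acid; 15 pivalaldehyde
Product: 16 (2R,5R)-2-tert-butyl-5-methyl-1,3-dioxolan-4-one
Conditions: TsOH (cat.), pentane, reflux with water separator; crystallisation of the cis isomer
Reagents that add atoms: none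
Why: Acid-catalysed acetalisation should give mainly the cis dioxolanone, in which the acetal carbon stores the lactate configuration (first stage of self-regeneration of stereocentres).

Step 10
Reactants: 13 (1S,2S,3R)-1-bromo-3-(2-bromoethyl)-2-methyl-4-methylidene-2-(prop-2-en-1-yl)cyclohexane; 16 (2R,5R)-2-tert-butyl-5-methyl-1,3-dioxolan-4-one
Product: 18 (2R,5S)-5-{2-[(1R,2S,3S)-3-bromo-2-methyl-6-methylidene-2-(prop-2-en-1-yl)cyclohexyl]ethyl}-2-tert-butyl-5-methyl-1,3-dioxolan-4-one, via lithium enolate 17 (not isolated)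
Conditions: 16, LiN(iPr)2, THF, −78 °C; then 13, DMPU, NaI (cat.), −78 to −20 °C
Reagents that add atoms: none
Why: The dioxolanone enolate should be alkylated by the primary bromide anti to the tert-butyl group (Seebach alkylation), so the chain replaces the lactate hydrogen with retention and sets the side-chain carbinol centre (S in the target); the neopentyl-type ring bromide should not react.

Step 11
Reactants: 18 (2R,5S)-5-{2-[(1R,2S,3S)-3-bromo-2-methyl-6-methylidene-2-(prop-2-en-1-yl)cyclohexyl]ethyl}-2-tert-butyl-5-methyl-1,3-dioxolan-4-one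
Product: 19 (2R,5S)-5-{2-[(3S,4S,5S,6S)-6-bromo-5-methyl-5-(prop-2-en-1-yl)-1-oxaspiro[2.5]octan-4-yl]ethyl}-2-tert-butyl-5-methyl-1,3-dioxolan-4-one (epoxide oxygen trans to the C1 side chain)
Conditions: mCPBA (1 equiv), NaHCO3, CH2Cl2, 0 °C
Reagents that add atoms: 3-chloroperoxybenzoic acid, OOC(=O)c1cccc(Cl)c1
Why: Peracid epoxidation should be fastest at the 1,1-disubstituted exocyclic alkene and should occur from the equatorial face, because the axial face is blocked by the syn-axial C2 methyl; this places oxygen trans to the C1 side chain.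

Step 12
Reactants: 19 spiro-epoxide (as named in step 11)
Product: 20 (2S)-4-[(1S,2S,3S,6S)-3-bromo-6-hydroxy-2,6-dimethyl-2-(prop-2-en-1-yl)cyclohexyl]-2-methylbutane-1,2-diol
Conditions: LiAlH4, Et2O, 0 °C
Reagents that add atoms: none
Why: Hydride should open the spiro-epoxide at its CH2 carbon to give the tertiary alcohol with axial methyl (C6 as in the target) and reduce the dioxolanone to the 1,2-diol; the hindered secondary bromide next to the quaternary carbon should resist SN2 hydride attack at 0 °C.

Step 13
Reactants: 20 (2S)-4-[(1S,2S,3S,6S)-3-bromo-6-hydroxy-2,6-dimethyl-2-(prop-2-en-1-yl)cyclohexyl]-2-methylbutane-1,2-diol; 21 2-methylbut-3-en-2-ol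
Product: 22 (2S)-4-{(1S,2S,3S,6S)-3-bromo-6-hydroxy-2-[(2E)-4-hydroxy-4-methylpent-2-en-1-yl]-2,6-dimethylcyclohexyl}-2-methylbutane-1,2-diol
Conditions: second-generation Hoveyda–Grubbs catalyst (5 mol %), 21 (excess), CH2Cl2, 40 °C
Reagents that add atoms: none
Why: Olefin cross-metathesis of the terminal allyl group with an excess of the hindered tertiary allylic alcohol should give the E-disubstituted alkene under thermodynamic control.

Step 14
Reactants: 22 (as named in step 13)
Product: 23 (2S)-4-{(1S,2S,3S,6S)-3-bromo-6-hydroxy-2-[(2E)-4-hydroxy-4-methylpent-2-en-1-yl]-2,6-dimethylcyclohexyl}-2-hydroxy-2-methylbutanal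
Conditions: TEMPO (cat.), PhI(OAc)2, CH2Cl2, rt
Reagents that add atoms: none
Why: TEMPO-catalysed oxidation should be selective for the only primary alcohol; the α-carbon is fully substituted, so the α-hydroxy aldehyde cannot epimerise.

Step 15
Reactants: 23 (as named in step 14)
Product: 24 (1S,2S,3S,4S)-4-bromo-2-[(3S)-3-hydroxy-3-methylpent-4-en-1-yl]-3-[(2E)-4-hydroxy-4-methylpent-2-en-1-yl]-1,3-dimethylcyclohexan-1-ol
Conditions: Ph3PCH3Br, KOtBu (excess), THF, 0 °C to rt
Reagents that add atoms: methyltriphenylphosphonium bromide, C[P+](c1ccccc1)(c1ccccc1)c1ccccc1.[Br-]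
Why: Wittig methylenation with excess ylide (which also deprotonates the hydroxyl groups) should convert the aldehyde to the vinyl group and complete the target.

**Compound list**

1 | 3-acetyloxolan-2-one | CC(=O)C1CCOC1=O | starting material
2 | 1-chloro-3-iodopropane | ClCCCI | starting material
3 | 3-(5-chloro-2-hydroxypentan-2-yl)oxolan-2-one (formed as its samarium alkoxide) | CC(O)(CCCCl)C1CCOC1=O | intermediate
4 | 3-hydroxy-2-(2-hydroxyethyl)-3-methylcyclohexan-1-one | CC1(O)CCCC(=O)C1CCO | intermediate
5 | 2-(2-hydroxyethyl)-3-methylcyclohex-2-en-1-one | CC1=C(CCO)C(=O)CCC1 | intermediate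
6 | 2-[2-(acetyloxy)ethyl]-3-methylcyclohexa-1,3-dien-1-yl acetate | CC(=O)OCCC1=C(OC(C)=O)CCC=C1C | intermediate
7 | 2-(3-hydroxy-2-methyl-6-oxocyclohex-1-en-1-yl)ethyl acetate (racemic) | CC(=O)OCCC1=C(C)C(O)CCC1=O | intermediate
8 | (1R)-3-[2-(acetyloxy)ethyl]-2-methyl-4-oxocyclohex-2-en-1-yl acetate | CC(=O)OCCC1=C(C)[C@H](OC(C)=O)CCC1=O | intermediate
9 | (4R)-4-hydroxy-2-(2-hydroxyethyl)-3-methylcyclohex-2-en-1-one | OCCC1=C(C)[C@H](O)CCC1=O | intermediate
10 | (4S)-4-bromo-2-(2-bromoethyl)-3-methylcyclohex-2-en-1-one | BrCCC1=C(C)[C@@H](Br)CCC1=O | intermediate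
11 | trichlorotitanium enolate of 12 | Cl[Ti](Cl)(Cl)OC1=C(CCBr)[C@](C)(CC=C)[C@@H](Br)CC1 | intermediate
12 | (2S,3S,4S)-4-bromo-2-(2-bromoethyl)-3-methyl-3-(prop-2-en-1-yl)cyclohexan-1-one | BrCC[C@H]1[C@](C)(CC=C)[C@@H](Br)CCC1=O | intermediate
13 | (1S,2S,3R)-1-bromo-3-(2-bromoethyl)-2-methyl-4-methylidene-2-(prop-2-en-1-yl)cyclohexane | BrCC[C@H]1[C@](C)(CC=C)[C@@H](Br)CCC1=C | intermediate
14 | (R)-lactic acid | C[C@@H](O)C(=O)O | starting material
15 | pivalaldehyde | CC(C)(C)C=O | starting material
16 | (2R,5R)-2-tert-butyl-5-methyl-1,3-dioxolan-4-one | C[C@H]1O[C@@H](C(C)(C)C)OC1=O | intermediate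
17 | lithium enolate of 16 | [Li]OC1=C(C)O[C@@H](C(C)(C)C)O1 | intermediate
18 | (2R,5S)-5-{2-[(1R,2S,3S)-3-bromo-2-methyl-6-methylidene-2-(prop-2-en-1-yl)cyclohexyl]ethyl}-2-tert-butyl-5-methyl-1,3-dioxolan-4-one | C[C@@]1(CC[C@H]2[C@](C)(CC=C)[C@@H](Br)CCC2=C)O[C@@H](C(C)(C)C)OC1=O | intermediate
19 | (2R,5S)-5-{2-[(3S,4S,5S,6S)-6-bromo-5-methyl-5-(prop-2-en-1-yl)-1-oxaspiro[2.5]octan-4-yl]ethyl}-2-tert-butyl-5-methyl-1,3-dioxolan-4-one | C[C@@]1(CC[C@H]2[C@](C)(CC=C)[C@@H](Br)CC[C@@]23CO3)O[C@@H](C(C)(C)C)OC1=O | intermediate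
20 | (2S)-4-[(1S,2S,3S,6S)-3-bromo-6-hydroxy-2,6-dimethyl-2-(prop-2-en-1-yl)cyclohexyl]-2-methylbutane-1,2-diol | OC[C@@](C)(O)CC[C@H]1[C@](C)(CC=C)[C@@H](Br)CC[C@]1(C)O | intermediate
21 | 2-methylbut-3-en-2-ol | CC(C)(O)C=C | starting material
22 | (2S)-4-{(1S,2S,3S,6S)-3-bromo-6-hydroxy-2-[(2E)-4-hydroxy-4-methylpent-2-en-1-yl]-2,6-dimethylcyclohexyl}-2-methylbutane-1,2-diol | OC[C@@](C)(O)CC[C@H]1[C@](C)(C/C=C/C(C)(C)O)[C@@H](Br)CC[C@]1(C)O | intermediate
23 | (2S)-4-{(1S,2S,3S,6S)-3-bromo-6-hydroxy-2-[(2E)-4-hydroxy-4-methylpent-2-en-1-yl]-2,6-dimethylcyclohexyl}-2-hydroxy-2-methylbutanal | O=C[C@@](C)(O)CC[C@H]1[C@](C)(C/C=C/C(C)(C)O)[C@@H](Br)CC[C@]1(C)O | intermediate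
24 | (1S,2S,3S,4S)-4-bromo-2-[(3S)-3-hydroxy-3-methylpent-4-en-1-yl]-3-[(2E)-4-hydroxy-4-methylpent-2-en-1-yl]-1,3-dimethylcyclohexan-1-ol | C=C[C@@](C)(O)CC[C@H]1[C@](C)(C/C=C/C(C)(C)O)[C@@H](Br)CC[C@]1(C)O | target

**Step count and risks**

Total step count: 15. Longest linear sequence: 14 steps (steps 1–8 and 10–15; step 9 prepares 16 in a side branch).

Steps most likely to fail:

1. Step 1 (key annulation). What may go wrong: protonation of the first alkylsamarium by the acidic C–H between the two carbonyl groups of 1, loss of the chloropropyl unit as cyclopropane by 1,3-elimination, or over-reduction of the ketone before the ring closes. Fallback, from 1 and back at 5, making the same two bonds in separate operations: indium-mediated Barbier allylation of the acetyl ketone (In, allyl bromide, THF–H2O) should give the homoallylic alcohol 3-(2-hydroxypent-4-en-2-yl)oxolan-2-one F1. Hydroboration with 9-BBN followed by iodination (I2, NaOMe, 0 °C) should give 3-(2-hydroxy-5-iodopentan-2-yl)oxolan-2-one F2. SmI2/HMPA in THF should then close the ring by intramolecular nucleophilic acyl substitution on the lactone to 4, which dehydrates to 5 on the same acidic work-up.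

2. Step 7 (conjugate allylation). What may go wrong: sluggish addition to the tetrasubstituted enone, together with ionisation or chloride exchange of the allylic C–Br bond by the Lewis acid, which would erode the C3 configuration that steers the attack. Fallback, from 10 and back at 12: Lewis-acid-free conjugate allylation with an allylcopper reagent (allylMgBr, CuBr·SMe2, Me3SiCl, THF, −78 °C) should give the silyl enol ether {[(3S,4S)-4-bromo-2-(2-bromoethyl)-3-methyl-3-(prop-2-en-1-yl)cyclohex-1-en-1-yl]oxy}trimethylsilane F3, which is hydrolysed and equilibrated at C1 (TsOH, wet CH2Cl2) to 12.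

3. Step 4 (enzymatic resolution). What may go wrong: poor discrimination of the two enantiomers of 7 by the enzyme, because the carbinol carbon is flanked by a fully substituted alkene carbon, so that 8 would be obtained with low enantiomeric purity. Fallback, from 7 and back at 9, by classical resolution through covalent diastereomers: esterification of racemic 7 with (S)-2-methoxy-2-phenylacetic acid (DCC, DMAP, CH2Cl2), chromatographic separation of the two diastereomeric esters, and methanolysis (K2CO3, MeOH, 0 °C) of the ester of the (R)-carbinol, (1R)-3-[2-(acetyloxy)ethyl]-2-methyl-4-oxocyclohex-2-en-1-yl (2S)-methoxy(phenyl)acetate F4, which should give 9.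

Further compounds
F1 | step 1 | 3-(2-hydroxypent-4-en-2-yl)oxolan-2-one | CC(O)(CC=C)C1CCOC1=O
F2 | step 1 | 3-(2-hydroxy-5-iodopentan-2-yl)oxolan-2-one | CC(O)(CCCI)C1CCOC1=O
F3 | step 7 | {[(3S,4S)-4-bromo-2-(2-bromoethyl)-3-methyl-3-(prop-2-en-1-yl)cyclohex-1-en-1-yl]oxy}trimethylsilane | C[Si](C)(C)OC1=C(CCBr)[C@](C)(CC=C)[C@@H](Br)CC1
F4 | step 4 | (1R)-3-[2-(acetyloxy)ethyl]-2-methyl-4-oxocyclohex-2-en-1-yl (2S)-methoxy(phenyl)acetate | CC(=O)OCCC1=C(C)[C@H](OC(=O)[C@@H](OC)c2ccccc2)CCC1=O
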